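## The problem

CNP0170223.1 is (2S,3R,4R)-4-(3-hydroxy-4-methoxyphenyl)-6,7-dimethoxy-2,3-dimethyl-3,4-dihydronaphthalen-1(2H)-one. A veratrole ring (ring A) is fused through C4a–C8a to a carbocycle (ring B) that carries the ketone at C1, methyl groups at C2 and C3, and the pendant aryl group at C4. The ring fusion is trivial. The task is the run of three contiguous stereocentres on ring B, with the C3 methyl cis to the C4 aryl group and trans to the C2 methyl, in one absolute sense. C4 is a diarylmethine that cannot be corrected once made, so it must be set first and with absolute control. C3 can then be set relative to C4, but the cis arrangement is the less stable one while C3 carries an acyl-type group, so it has to be formed kinetically and kept from base. C2 lies alpha to the ketone and can be left to equilibrium, which should favour the target because the C2 epimer would hold its methyl group syn-diaxial to the pseudoaxial C4 aryl group. The sensitive features are the free phenol, the electron-rich 1,2-dihydronaphthalene intermediates (acid-labile and one oxidation away from a naphthalene), and the tetralone itself, which aromatizes to a naphthol under basic oxidizing conditions. The enabling feature is that C4 bears the aryl group next to C3, and the C3 methyl can be traced to a carboxyl-level carbon. If ring B is drawn as the second ring of a naphthalene with an oxazoline on C3, that group activates C4 toward an aryl anion and holds the resulting charge on C3. The C1=C2 double bond that remains already bears the C2 methyl and marks C1 for oxygen.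

(Discussion uses the tetralone numbering of the target; compound names use the locants of their own nomenclature.)

## Retrosynthesis

**Phenol protecting group.** Target 28 is traced to its benzyl ether 27 by cutting the O–CH2Ph bond. A benzyl ether is preferred to a silyl or acetal group because it passes unchanged through aryllithium, hydride, borane, alkaline peroxide, periodinane and methoxide. The forward step must remove it without reducing the aryl ketone.

**C2 configuration.** Ketone 27 is traced to its C2 epimer 26 with no bond cut. C2 is treated as a thermodynamically controlled centre, so the route need not deliver it correctly at first. The forward step asks only that equilibrium lies on the side of the 2,3-trans isomer.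

**C1 oxygen.** Ketone 26 comes from alcohol 25, whose C1–O and C2–H bonds are cut back to the trisubstituted styrene-type alkene 23. Benzylic oxidation of a saturated tetralin would not tell C1 from the doubly benzylic C4, whereas the alkene fixes the position. Precursor 23 has lost the carbonyl and one stereocentre. The forward hydroboration must place boron on the benzylic CH carbon.

**C3 methyl.** The C3 methyl of 23 is traced through tosylate 22, alcohol 21 and aldehyde 20 to the oxazoline carbon of 17. This raises C3 to the carboxyl oxidation level, which is what makes the next cut possible. The forward sequence must unmask and reduce without base, so that the cis relationship survives.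

**C4–aryl bond (key disconnection).** Adduct 17 is cut at the C4–aryl bond and the C3–H bond to the flat naphthyl oxazoline 12 and aryl bromide 14, the latter used as its lithium derivative 15. A Friedel–Crafts closure of C4–C4a would give no absolute control and tends toward the trans arrangement. A C3–C4 cut is discussed under Alternative 2. Precursor 12 has no stereocentre except that of the auxiliary. The forward reaction must choose C4 over all other positions, one face of the ring, the cis mode of protonation, and addition over deprotonation of the neighbouring methyl group.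

**Auxiliary.** Oxazoline 12 is cut at its ring C–O bond and the amide C–N bond, through mesylate-activated amide 10, to naphthoic acid 7 and (R)-tert-leucinol 8. Both steps are routine.

**Naphthalene ring.** Acid 7 comes from ester 6 and its dihydro form 5. The two ring B bonds of 5 that join the benzylic CH2 groups to the alkynoate carbons are cut to the o-quinodimethane 4 and methyl but-2-ynoate 3. Diene 4 is released from dibromide 2, made from veratrole 1 by double bromomethylation. Placing methyl and carboxyl on adjacent beta positions of a preformed naphthalene would be awkward, and the symmetric diene removes any regiochemical question.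

**Aryl partner.** Bromide 14 is cut at the O–benzyl bond to commercial 5-bromo-2-methoxyphenol 13.

## Roads not taken

**Alternative 1:** The cut removes ring A: C4a–C8a, C5–C6 and C7–C8.
- Forward key step: Cp*RuCl(cod) joins the two terminal alkynes of the 1,7-diyne A2 (a 6-aryl-4,5-dimethylocta-1,7-diyn-3-one carrying all three stereocentres) with 1,2-bis(pinacolboryl)ethyne, closing rings A and B together to the 6,7-diborylated tetralone A1.
- Merits: the step is catalytic and neutral, and the two C–B bonds of A1 would allow the ring A oxygen pattern to be varied late.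
- Weak points: the step creates no stereocentre. All three must be built on the open chain of A2, where C4 is both benzylic and propargylic and C2 is alpha to a terminal ynone; both are prone to epimerization, and the ynone is a Michael acceptor. After the key step, two C–B oxidations and two O-methylations only recreate the veratrole ring that is a commodity.
- Comparison: this road is better in convergence and needs no stoichiometric auxiliary. The chosen plan sets against it a key step that creates two of the three stereocentres on a rigid ring and a ring A that is bought correctly oxygenated.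

**Alternative 2:** The cut is the C3–C4 bond of ring B, taken as a double bond.
- Forward key step: low-valent titanium from TiCl4 and Zn couples the methyl ketone and the diaryl ketone of diketone A4 (McMurry reaction) to the tetrasubstituted 1,2-dihydronaphthalene A3. Once the silyl group of A3 is removed, the C1 hydroxyl would steer a cationic complex such as [Ir(cod)(PCy3)(py)]PF6 to add hydrogen across C3=C4.
- Merits: syn addition of hydrogen guarantees the cis C3/C4 relationship, no epimerizable cis aldehyde is carried, and the C1 oxygen is present from the start.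
- Weak points: a tetrasubstituted alkene bearing an aryl group at C4 and conjugated to ring A is among the slowest to hydrogenate. The directing hydroxyl is homoallylic to C4. Whether the face it selects is also trans to the C2 methyl depends on the C1/C2 relationship in A4, which needs its own enantioselective aldol. The McMurry step uses stoichiometric titanium on a benzophenone prone to pinacol formation, next to a benzylic silyl ether.
- Comparison: this road is as good or better in the certainty of the cis relationship. The chosen plan sets against it absolute and relative control from one auxiliary-directed operation on an aromatic precursor six steps from veratrole, and a hydroboration of a trisubstituted alkene in place of a hindered hydrogenation.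

**Alternative 3:** The cut removes both methyl groups from the naphthoquinone monoketal A6.
- Forward key step: Me2Zn adds to C3 under Cu(OTf)2 and a chiral phosphoramidite, and the zinc enolate is methylated at C2 with MeI to give the trans-dimethyl ketal A5.
- Merits: enantiocontrol is catalytic, and the trans C2/C3 relationship is set directly instead of by late equilibration.
- Weak points: the zinc enolate leading to A5 has a ketal methoxy group in the beta position, so loss of methanol and aromatization to a naphthol threatens both new centres. Zinc enolates react sluggishly with MeI. The aryl group is still missing: C1 must be masked, the C4 ketal opened, an arylmetal added and the tertiary benzylic hydroxyl removed, with C4 set only by substrate control.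
- Comparison: this road is better in catalytic asymmetric induction and in the direct trans-dimethyl relationship. The chosen plan sets against it that the hardest centre, the diarylmethine C4, is made first under reagent control, and the aryl ring arrives in the same step that breaks aromaticity.

Key step: step 8

Remark on the chemistry: the aryllithium is taken to be delivered to the naphthalene face opposite the tert-butyl group of the nitrogen-bound oxazoline. This assumed facial sense rests on the accepted steric model, not on a confirmed case, and it makes (R)-tert-leucinol 8 the auxiliary for the (4R) target. If the sense proves opposite, the (S)-enantiomer of 8 is used and nothing else changes.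

## Route

Step 1
Reactants: 1 veratrole
Product: 2 1,2-bis(bromomethyl)-4,5-dimethoxybenzene
Conditions: (CH2O)n, 33% HBr in AcOH, rt
Reagents that add atoms: paraformaldehyde (as formaldehyde), C=O; hydrogen bromide, Br
Why: Double electrophilic bromomethylation (Blanc-type) of the activated ring; the two methoxy groups direct both CH2Br groups to the 4- and 5-positions.

Step 2
Reactants: 2 1,2-bis(bromomethyl)-4,5-dimethoxybenzene; 3 methyl but-2-ynoate
Product: 5 methyl 6,7-dimethoxy-3-methyl-1,4-dihydronaphthalene-2-carboxylate, via 4,5-dimethoxy-o-quinodimethane 4 (not isolated)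
Conditions: NaI, DMF, 70 °C, excess 3
Reagents that add atoms: none
Why: Finkelstein exchange and iodide-induced 1,4-elimination release the o-quinodimethane, which is trapped by the alkynoate in a Diels–Alder reaction driven by re-aromatization of ring A; the symmetric diene leaves no regiochemical question.

Step 3
Reactants: 5 methyl 6,7-dimethoxy-3-methyl-1,4-dihydronaphthalene-2-carboxylate
Product: 6 methyl 6,7-dimethoxy-3-methylnaphthalene-2-carboxylate
Conditions: DDQ, toluene, rt → 60 °C
Reagents that add atoms: none
Why: Quinone dehydrogenation of a 1,4-dihydronaphthalene; hydride loss from the doubly allylic-benzylic CH2 and proton loss give the naphthalene.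

Step 4
Reactants: 6 methyl 6,7-dimethoxy-3-methylnaphthalene-2-carboxylate
Product: 7 6,7-dimethoxy-3-methylnaphthalene-2-carboxylic acid
Conditions: LiOH, THF/MeOH/H2O, 60 °C; then 1 M HCl
Reagents that add atoms: lithium hydroxide, [Li+].[OH-]
Why: Ordinary ester saponification; warming compensates for the ortho methyl group.

Step 5
Reactants: 7 6,7-dimethoxy-3-methylnaphthalene-2-carboxylic acid; 8 (R)-tert-leucinol
Product: 10 N-[(2R)-1-hydroxy-3,3-dimethylbutan-2-yl]-6,7-dimethoxy-3-methylnaphthalene-2-carboxamide, via acid chloride 9 (not isolated)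
Conditions: (COCl)2, DMF (cat.), CH2Cl2, 0 °C → rt; then 8, Et3N, CH2Cl2, 0 °C → rt
Reagents that add atoms: none
Why: Acid chloride formation and N-acylation of the amino alcohol; the amine reacts ahead of the hindered primary hydroxyl.

Step 6
Reactants: 10 N-[(2R)-1-hydroxy-3,3-dimethylbutan-2-yl]-6,7-dimethoxy-3-methylnaphthalene-2-carboxamide
Product: 12 (4R)-4-tert-butyl-2-(6,7-dimethoxy-3-methylnaphthalen-2-yl)-4,5-dihydro-1,3-oxazole, via mesylate 11 (not isolated)
Conditions: MsCl, Et3N, CH2Cl2, 0 → 40 °C
Reagents that add atoms: none
Why: O-mesylation followed by 5-exo-tet displacement by the amide oxygen gives the oxazoline; the stereocentre is not involved.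

Step 7
Reactants: 13 5-bromo-2-methoxyphenol
Product: 14 2-(benzyloxy)-4-bromo-1-methoxybenzene
Conditions: BnBr, K2CO3, DMF, rt
Reagents that add atoms: benzyl bromide, BrCc1ccccc1
Why: Williamson etherification of the phenoxide; the benzyl ether tolerates every later reagent and is removed last.

Step 8
Reactants: 12 (4R)-4-tert-butyl-2-(6,7-dimethoxy-3-methylnaphthalen-2-yl)-4,5-dihydro-1,3-oxazole; 14 2-(benzyloxy)-4-bromo-1-methoxybenzene
Product: 17 (4R)-2-[(1R,2R)-1-(3-benzyloxy-4-methoxyphenyl)-6,7-dimethoxy-3-methyl-1,2-dihydronaphthalen-2-yl]-4-tert-butyl-4,5-dihydro-1,3-oxazole (aryl and oxazoline cis), via aryllithium 15 (not isolated), via lithium azaenolate 16 (not isolated)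
Conditions: t-BuLi (2 equiv per 14), THF, −78 °C; then 12, THF, −78 → −45 °C; then CF3CO2H, THF, −78 °C
Reagents that add atoms: none
Why: Bromine–lithium exchange with two equivalents of t-BuLi gives 15 and destroys the t-BuBr formed, so no alkyl halide is left to alkylate the azaenolate. 15 binds the oxazoline nitrogen of 12 in the rotamer whose C=N points to the unsubstituted naphthalene C1 and transfers its aryl group to C1 in a conjugate addition across C1=C2–C=N; only the substituted ring loses aromaticity and the charge rests in lithium azaenolate 16. The closest known reaction type is the tandem organolithium addition–electrophile trapping of chiral 1- and 2-naphthyl oxazolines, here with a proton as the electrophile; no ring is closed. The C1 stereocentre (C4 of 28) is controlled by the auxiliary: the tert-butyl group screens one face of the nitrogen-bound reagent, the aryl group enters anti to it, and the (R)-auxiliary should therefore give the (1R) configuration. The C2 stereocentre (C3 of 28) is controlled by the new aryl group: CF3CO2H at −78 °C protonates the azaenolate carbon on the face away from it, which leaves oxazoline and aryl cis, the kinetic and less stable arrangement. Site selectivity follows from the naphthalene itself, since attack at C3 would interrupt both rings. Addition has to outrun deprotonation of the 3-methyl group; the low kinetic basicity of an aryllithium, the low temperature and the nitrogen-directed geometry that holds the reagent on the C1 side are what should secure this. The cis adduct must not meet base, so the quench is acidic and the work-up cold and neutral.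

Step 9
Reactants: 17 (4R)-2-[(1R,2R)-1-(3-benzyloxy-4-methoxyphenyl)-6,7-dimethoxy-3-methyl-1,2-dihydronaphthalen-2-yl]-4-tert-butyl-4,5-dihydro-1,3-oxazole
Product: 20 (1R,2R)-1-(3-benzyloxy-4-methoxyphenyl)-6,7-dimethoxy-3-methyl-1,2-dihydronaphthalene-2-carbaldehyde, via N-methyloxazolinium triflate 18 (not isolated), via N-methyloxazolidine 19 (not isolated)
Conditions: MeOTf, CH2Cl2, 0 °C → rt; NaBH4, THF/MeOH, 0 °C; (CO2H)2, THF/H2O, rt
Reagents that add atoms: water, O
Why: Standard reductive unmasking of an oxazoline: N-methylation makes C2 of the heterocycle electrophilic, hydride gives the N,O-aminal, and mild aqueous acid releases the aldehyde without base, so the cis C3 centre should be kept.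

Step 10
Reactants: 20 (1R,2R)-1-(3-benzyloxy-4-methoxyphenyl)-6,7-dimethoxy-3-methyl-1,2-dihydronaphthalene-2-carbaldehyde
Product: 21 [(1R,2R)-1-(3-benzyloxy-4-methoxyphenyl)-6,7-dimethoxy-3-methyl-1,2-dihydronaphthalen-2-yl]methanol
Conditions: NaBH4, MeOH, 0 °C (crude 20 used at once)
Reagents that add atoms: none
Why: Borohydride reduction of the aldehyde; immediate reduction removes the only acidic C–H alpha to a carbonyl and so fixes the cis relationship for good.

Step 11
Reactants: 21 [(1R,2R)-1-(3-benzyloxy-4-methoxyphenyl)-6,7-dimethoxy-3-methyl-1,2-dihydronaphthalen-2-yl]methanol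
Product: 22 [(1R,2R)-1-(3-benzyloxy-4-methoxyphenyl)-6,7-dimethoxy-3-methyl-1,2-dihydronaphthalen-2-yl]methyl 4-methylbenzenesulfonate
Conditions: TsCl, pyridine, DMAP (cat.), CH2Cl2, 0 °C → rt
Reagents that add atoms: p-toluenesulfonyl chloride, Cc1ccc(cc1)S(Cl)(=O)=O
Why: Sulfonylation of an unhindered primary alcohol.

Step 12
Reactants: 22 [(1R,2R)-1-(3-benzyloxy-4-methoxyphenyl)-6,7-dimethoxy-3-methyl-1,2-dihydronaphthalen-2-yl]methyl 4-methylbenzenesulfonate
Product: 23 (1R,2R)-1-(3-benzyloxy-4-methoxyphenyl)-6,7-dimethoxy-2,3-dimethyl-1,2-dihydronaphthalene (aryl and C2 methyl cis)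
Conditions: LiEt3BH, THF, 0 °C → rt
Reagents that add atoms: none
Why: SN2 displacement of a primary sulfonate by a strongly nucleophilic borohydride, reliable for beta-branched primary centres; no stereocentre is touched.

Step 13
Reactants: 23 (1R,2R)-1-(3-benzyloxy-4-methoxyphenyl)-6,7-dimethoxy-2,3-dimethyl-1,2-dihydronaphthalene
Product: 25 (1S,2R,3R,4R)-4-(3-benzyloxy-4-methoxyphenyl)-6,7-dimethoxy-2,3-dimethyl-1,2,3,4-tetrahydronaphthalen-1-ol, via alkylborane 24 (not isolated)
Conditions: BH3·THF, THF, 0 °C → rt; then NaOH, H2O2, 0 °C → rt
Reagents that add atoms: hydrogen peroxide, OO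
Why: Hydroboration–oxidation of a trisubstituted alkene places boron on the less substituted benzylic carbon C1; syn addition from the face opposite the pseudoaxial aryl group is expected to give the C2 methyl cis to the C3 methyl, and any facial leakage converges because C1 is oxidized and C2 equilibrated afterwards.

Step 14
Reactants: 25 (1S,2R,3R,4R)-4-(3-benzyloxy-4-methoxyphenyl)-6,7-dimethoxy-2,3-dimethyl-1,2,3,4-tetrahydronaphthalen-1-ol
Product: 26 (2R,3R,4R)-4-(3-benzyloxy-4-methoxyphenyl)-6,7-dimethoxy-2,3-dimethyl-3,4-dihydronaphthalen-1(2H)-one (2,3-cis, 3,4-cis)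
Conditions: Dess–Martin periodinane, NaHCO3, CH2Cl2, rt
Reagents that add atoms: none
Why: Dess–Martin oxidation of a secondary benzylic alcohol under buffered, non-enolizing conditions; the protected phenol and the diarylmethine C–H are left alone.

Step 15
Reactants: 26 (2R,3R,4R)-4-(3-benzyloxy-4-methoxyphenyl)-6,7-dimethoxy-2,3-dimethyl-3,4-dihydronaphthalen-1(2H)-one
Product: 27 (2S,3R,4R)-4-(3-benzyloxy-4-methoxyphenyl)-6,7-dimethoxy-2,3-dimethyl-3,4-dihydronaphthalen-1(2H)-one (2,3-trans, 3,4-cis)
Conditions: NaOMe (cat.), MeOH, rt, under argon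
Reagents that add atoms: none
Why: Base-mediated epimerization through the enolate; in 26 the C2 methyl is syn-diaxial to the pseudoaxial C4 aryl group, whereas 27 has both methyl groups equatorial, so equilibrium should lie on the side of 27; C3 and C4 are not acidic under these conditions, and air is excluded to prevent aromatization to a naphthol.

Step 16
Reactants: 27 (2S,3R,4R)-4-(3-benzyloxy-4-methoxyphenyl)-6,7-dimethoxy-2,3-dimethyl-3,4-dihydronaphthalen-1(2H)-one
Product: 28 (2S,3R,4R)-4-(3-hydroxy-4-methoxyphenyl)-6,7-dimethoxy-2,3-dimethyl-3,4-dihydronaphthalen-1(2H)-one (CNP0170223.1)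
Conditions: H2 (1 atm), 10% Pd/C, EtOAc, rt
Reagents that add atoms: none
Why: Hydrogenolysis of a benzyl aryl ether; the ketone, made electron-rich by the para methoxy group, and the C4–H bond are not expected to react under these mild neutral conditions.

## Compound list

1 | veratrole (1,2-dimethoxybenzene) | COc1ccccc1OC | starting material
2 | 1,2-bis(bromomethyl)-4,5-dimethoxybenzene | COc1cc(CBr)c(CBr)cc1OC | intermediate
3 | methyl but-2-ynoate | CC#CC(=O)OC | starting material
4 | 4,5-dimethoxy-o-quinodimethane (2,3-dimethoxy-5,6-dimethylidenecyclohexa-1,3-diene) | C=C1C=C(OC)C(OC)=CC1=C | intermediate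
5 | methyl 6,7-dimethoxy-3-methyl-1,4-dihydronaphthalene-2-carboxylate | COC(=O)C1=C(C)Cc2cc(OC)c(OC)cc2C1 | intermediate
6 | methyl 6,7-dimethoxy-3-methylnaphthalene-2-carboxylate | COC(=O)c1cc2cc(OC)c(OC)cc2cc1C | intermediate
7 | 6,7-dimethoxy-3-methylnaphthalene-2-carboxylic acid | COc1cc2cc(C)c(cc2cc1OC)C(O)=O | intermediate
8 | (R)-tert-leucinol, (2R)-2-amino-3,3-dimethylbutan-1-ol | CC(C)(C)[C@@H](N)CO | starting material
9 | 6,7-dimethoxy-3-methylnaphthalene-2-carbonyl chloride | COc1cc2cc(C)c(cc2cc1OC)C(Cl)=O | intermediate
10 | N-[(2R)-1-hydroxy-3,3-dimethylbutan-2-yl]-6,7-dimethoxy-3-methylnaphthalene-2-carboxamide | COc1cc2cc(C)c(cc2cc1OC)C(=O)N[C@H](C(C)(C)C)CO | intermediate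
11 | (2R)-2-[(6,7-dimethoxy-3-methylnaphthalene-2-carbonyl)amino]-3,3-dimethylbutyl methanesulfonate | COc1cc2cc(C)c(cc2cc1OC)C(=O)N[C@H](C(C)(C)C)COS(C)(=O)=O | intermediate
12 | (4R)-4-tert-butyl-2-(6,7-dimethoxy-3-methylnaphthalen-2-yl)-4,5-dihydro-1,3-oxazole | COc1cc2cc(C)c(cc2cc1OC)C1=N[C@H](C(C)(C)C)CO1 | intermediate
13 | 5-bromo-2-methoxyphenol | COc1ccc(Br)cc1O | starting material
14 | 2-(benzyloxy)-4-bromo-1-methoxybenzene | COc1ccc(Br)cc1OCc1ccccc1 | intermediate
15 | (3-benzyloxy-4-methoxyphenyl)lithium | [Li]c1ccc(OC)c(OCc2ccccc2)c1 | intermediate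
16 | lithium azaenolate from 12 and 15 (N-lithio ketene N,O-acetal, (1R) at the aryl-bearing carbon, (4R) in the heterocycle) | COc1ccc([C@@H]2c3cc(OC)c(OC)cc3C=C(C)C2=C2N([Li])[C@H](C(C)(C)C)CO2)cc1OCc1ccccc1 | intermediate
17 | (4R)-2-[(1R,2R)-1-(3-benzyloxy-4-methoxyphenyl)-6,7-dimethoxy-3-methyl-1,2-dihydronaphthalen-2-yl]-4-tert-butyl-4,5-dihydro-1,3-oxazole (aryl and oxazoline cis) | COc1ccc([C@@H]2c3cc(OC)c(OC)cc3C=C(C)[C@@H]2C2=N[C@H](C(C)(C)C)CO2)cc1OCc1ccccc1 | intermediate
18 | N-methyloxazolinium trifluoromethanesulfonate of 17 | COc1ccc([C@@H]2c3cc(OC)c(OC)cc3C=C(C)[C@@H]2C2=[N+](C)[C@H](C(C)(C)C)CO2)cc1OCc1ccccc1.[O-]S(=O)(=O)C(F)(F)F | intermediate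
19 | N-methyloxazolidine from 18 (aminal carbon as a mixture) | COc1ccc([C@@H]2c3cc(OC)c(OC)cc3C=C(C)[C@@H]2C2N(C)[C@H](C(C)(C)C)CO2)cc1OCc1ccccc1 | intermediate
20 | (1R,2R)-1-(3-benzyloxy-4-methoxyphenyl)-6,7-dimethoxy-3-methyl-1,2-dihydronaphthalene-2-carbaldehyde | COc1ccc([C@@H]2c3cc(OC)c(OC)cc3C=C(C)[C@@H]2C=O)cc1OCc1ccccc1 | intermediate
21 | [(1R,2R)-1-(3-benzyloxy-4-methoxyphenyl)-6,7-dimethoxy-3-methyl-1,2-dihydronaphthalen-2-yl]methanol | COc1ccc([C@@H]2c3cc(OC)c(OC)cc3C=C(C)[C@@H]2CO)cc1OCc1ccccc1 | intermediate
22 | [(1R,2R)-1-(3-benzyloxy-4-methoxyphenyl)-6,7-dimethoxy-3-methyl-1,2-dihydronaphthalen-2-yl]methyl 4-methylbenzenesulfonate | COc1ccc([C@@H]2c3cc(OC)c(OC)cc3C=C(C)[C@@H]2COS(=O)(=O)c4ccc(C)cc4)cc1OCc1ccccc1 | intermediate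
23 | (1R,2R)-1-(3-benzyloxy-4-methoxyphenyl)-6,7-dimethoxy-2,3-dimethyl-1,2-dihydronaphthalene | COc1ccc([C@@H]2c3cc(OC)c(OC)cc3C=C(C)[C@@H]2C)cc1OCc1ccccc1 | intermediate
24 | alkylborane from 23 (drawn as the monoalkylborane; boron on C1 on the face opposite the aryl group, C2 methyl cis to the C3 methyl) | COc1ccc([C@@H]2c3cc(OC)c(OC)cc3[C@@H](B)[C@H](C)[C@@H]2C)cc1OCc1ccccc1 | intermediate
25 | (1S,2R,3R,4R)-4-(3-benzyloxy-4-methoxyphenyl)-6,7-dimethoxy-2,3-dimethyl-1,2,3,4-tetrahydronaphthalen-1-ol | COc1ccc([C@@H]2c3cc(OC)c(OC)cc3[C@@H](O)[C@H](C)[C@@H]2C)cc1OCc1ccccc1 | intermediate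
26 | (2R,3R,4R)-4-(3-benzyloxy-4-methoxyphenyl)-6,7-dimethoxy-2,3-dimethyl-3,4-dihydronaphthalen-1(2H)-one | COc1ccc([C@@H]2c3cc(OC)c(OC)cc3C(=O)[C@H](C)[C@@H]2C)cc1OCc1ccccc1 | intermediate
27 | (2S,3R,4R)-4-(3-benzyloxy-4-methoxyphenyl)-6,7-dimethoxy-2,3-dimethyl-3,4-dihydronaphthalen-1(2H)-one | COc1ccc([C@@H]2c3cc(OC)c(OC)cc3C(=O)[C@@H](C)[C@@H]2C)cc1OCc1ccccc1 | intermediate
28 | (2S,3R,4R)-4-(3-hydroxy-4-methoxyphenyl)-6,7-dimethoxy-2,3-dimethyl-3,4-dihydronaphthalen-1(2H)-one (CNP0170223.1) | COc1ccc([C@@H]2c3cc(OC)c(OC)cc3C(=O)[C@@H](C)[C@@H]2C)cc1O | target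

## Step count and risks

Total step count: 16. Longest linear sequence: 15 steps (steps 1–6 and 8–16, from veratrole 1); step 7 is the one-step side branch.

**Step 8 (key step).**
- Most likely to go wrong: the aryllithium acts as a base on the naphthalene 3-methyl group (lateral deprotonation next to the oxazoline) instead of adding to C1. The laterally metalated species does not accept a nucleophile, so conversion stalls. Second in likelihood is erosion of the cis relationship by enolization at C3 during quench or work-up.
- Fallback: the methyl group is left off the naphthalene and put on last. The fallback sets out from amino alcohol 8 and bromide 14 and returns to the route at 27.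
- Commercial 6,7-dimethoxynaphthalene-2-carboxylic acid F1 is coupled with 8 as in step 5 to give the amide F2. Cyclization as in step 6 gives (4R)-4-tert-butyl-2-(6,7-dimethoxynaphthalen-2-yl)-4,5-dihydro-1,3-oxazole F3, which has no lateral protons and belongs to the substrate class on which this addition is best established.
- Aryllithium 15 and a cold CF3CO2H quench should give the cis adduct F4. The operations of steps 9–12 lead through the aldehyde F5, the alcohol F6 and the tosylate F7 to (1R,2S)-1-(3-benzyloxy-4-methoxyphenyl)-6,7-dimethoxy-2-methyl-1,2-dihydronaphthalene F8.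
- Hydroboration–oxidation as in step 13 gives the benzylic alcohol F9, and Dess–Martin oxidation gives the 3-methyl-4-aryltetralone F10.
- The lithium enolate of F10 (LiN(SiMe3)2, THF, −78 °C) is methylated with MeI on the face away from the pseudoaxial C4 aryl group, that is, trans to the C3 methyl, to give 27 directly. Any cis epimer is levelled under the conditions of step 15.
- The price is a less regioselective hydroboration (1,2-disubstituted in place of trisubstituted styrene) and the need to avoid double methylation.

**Step 2.**
- Most likely to go wrong: oligomerization of the o-quinodimethane outruns its capture by the only moderately reactive alkynoate, and the iodine formed attacks the electron-rich product.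
- Fallback: it sets out from dibromide 2 and returns at 5. Compound 2 is treated with HOCH2SO2Na and Bu4NBr in DMF to give the sultine 6,7-dimethoxy-1,4-dihydro-2,3-benzoxathiine 3-oxide F11. Heating F11 with excess 3 in toluene extrudes sulfur dioxide and releases 4 slowly, without halide or iodine, at a temperature where the alkynoate reacts faster.

**Step 9.**
- Most likely to go wrong: enolization of the beta,gamma-unsaturated aldehyde 20 during the acidic hydrolysis, with loss of the cis configuration at C3 or migration of the double bond into conjugation.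
- Fallback: the aldehyde oxidation level is avoided. The fallback sets out from 17 and returns at 21. Ring opening of 17 with CF3CO2H, H2O and Na2SO4 in THF gives the amino ester F12 (as its trifluoroacetate salt). N-Acetylation (Ac2O, pyridine) gives the acetamido ester F13 and blocks O-to-N acyl migration. LiAlH4 in THF at 0 °C reduces the ester to alcohol 21.

**Step 16.**
- Most likely to go wrong: over-reduction, with the aryl ketone hydrogenated to the benzylic alcohol or methylene compound while the benzyl ether is cleaved.
- Fallback: Lewis-acid debenzylation in place of hydrogenolysis, from 27 directly to 28: BCl3 and pentamethylbenzene in CH2Cl2 at −78 °C. The cation scavenger takes up the benzyl group, and the aryl methyl ethers and the ketone are not expected to react at this temperature. No new compound is made.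

## Further compounds

F1 | step 8 | 6,7-dimethoxynaphthalene-2-carboxylic acid | COc1cc2ccc(cc2cc1OC)C(O)=O
F2 | step 8 | N-[(2R)-1-hydroxy-3,3-dimethylbutan-2-yl]-6,7-dimethoxynaphthalene-2-carboxamide | COc1cc2ccc(cc2cc1OC)C(=O)N[C@H](C(C)(C)C)CO
F3 | step 8 | (4R)-4-tert-butyl-2-(6,7-dimethoxynaphthalen-2-yl)-4,5-dihydro-1,3-oxazole | COc1cc2ccc(cc2cc1OC)C1=N[C@H](C(C)(C)C)CO1
F4 | step 8 | (4R)-2-[(1R,2S)-1-(3-benzyloxy-4-methoxyphenyl)-6,7-dimethoxy-1,2-dihydronaphthalen-2-yl]-4-tert-butyl-4,5-dihydro-1,3-oxazole (aryl and oxazoline cis) | COc1ccc([C@@H]2c3cc(OC)c(OC)cc3C=C[C@@H]2C2=N[C@H](C(C)(C)C)CO2)cc1OCc1ccccc1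
F5 | step 8 | (1R,2S)-1-(3-benzyloxy-4-methoxyphenyl)-6,7-dimethoxy-1,2-dihydronaphthalene-2-carbaldehyde | COc1ccc([C@@H]2c3cc(OC)c(OC)cc3C=C[C@@H]2C=O)cc1OCc1ccccc1
F6 | step 8 | [(1R,2S)-1-(3-benzyloxy-4-methoxyphenyl)-6,7-dimethoxy-1,2-dihydronaphthalen-2-yl]methanol | COc1ccc([C@@H]2c3cc(OC)c(OC)cc3C=C[C@@H]2CO)cc1OCc1ccccc1
F7 | step 8 | [(1R,2S)-1-(3-benzyloxy-4-methoxyphenyl)-6,7-dimethoxy-1,2-dihydronaphthalen-2-yl]methyl 4-methylbenzenesulfonate | COc1ccc([C@@H]2c3cc(OC)c(OC)cc3C=C[C@@H]2COS(=O)(=O)c4ccc(C)cc4)cc1OCc1ccccc1
F8 | step 8 | (1R,2S)-1-(3-benzyloxy-4-methoxyphenyl)-6,7-dimethoxy-2-methyl-1,2-dihydronaphthalene | COc1ccc([C@@H]2c3cc(OC)c(OC)cc3C=C[C@@H]2C)cc1OCc1ccccc1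
F9 | step 8 | (3S,4R)-4-(3-benzyloxy-4-methoxyphenyl)-6,7-dimethoxy-3-methyl-1,2,3,4-tetrahydronaphthalen-1-ol (C1 epimers) | COc1ccc([C@@H]2c3cc(OC)c(OC)cc3C(O)C[C@@H]2C)cc1OCc1ccccc1
F10 | step 8 | (3S,4R)-4-(3-benzyloxy-4-methoxyphenyl)-6,7-dimethoxy-3-methyl-3,4-dihydronaphthalen-1(2H)-one | COc1ccc([C@@H]2c3cc(OC)c(OC)cc3C(=O)C[C@@H]2C)cc1OCc1ccccc1
F11 | step 2 | 6,7-dimethoxy-1,4-dihydro-2,3-benzoxathiine 3-oxide | COc1cc2COS(=O)Cc2cc1OC
F12 | step 9 | (2R)-2-amino-3,3-dimethylbutyl (1R,2R)-1-(3-benzyloxy-4-methoxyphenyl)-6,7-dimethoxy-3-methyl-1,2-dihydronaphthalene-2-carboxylate | COc1ccc([C@@H]2c3cc(OC)c(OC)cc3C=C(C)[C@@H]2C(=O)OC[C@H](N)C(C)(C)C)cc1OCc1ccccc1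
F13 | step 9 | (2R)-2-acetamido-3,3-dimethylbutyl (1R,2R)-1-(3-benzyloxy-4-methoxyphenyl)-6,7-dimethoxy-3-methyl-1,2-dihydronaphthalene-2-carboxylate | COc1ccc([C@@H]2c3cc(OC)c(OC)cc3C=C(C)[C@@H]2C(=O)OC[C@H](NC(C)=O)C(C)(C)C)cc1OCc1ccccc1
F0 | step 16 | none | none
A1 | alternative 1 | (2S,3R,4R)-4-(3-benzyloxy-4-methoxyphenyl)-2,3-dimethyl-6,7-bis(4,4,5,5-tetramethyl-1,3,2-dioxaborolan-2-yl)-3,4-dihydronaphthalen-1(2H)-one | COc1ccc([C@@H]2c3cc(B4OC(C)(C)C(C)(C)O4)c(B4OC(C)(C)C(C)(C)O4)cc3C(=O)[C@@H](C)[C@@H]2C)cc1OCc1ccccc1
A2 | alternative 1 | 6-(3-benzyloxy-4-methoxyphenyl)-4,5-dimethylocta-1,7-diyn-3-one (stereocentres as C2, C3 and C4 of 28) | COc1ccc([C@@H]([C@@H](C)[C@H](C)C(=O)C#C)C#C)cc1OCc1ccccc1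
A3 | alternative 2 | {[4-(3-benzyloxy-4-methoxyphenyl)-6,7-dimethoxy-2,3-dimethyl-1,2-dihydronaphthalen-1-yl]oxy}(tert-butyl)dimethylsilane | COc1ccc(C2=C(C)[C@@H](C)[C@H](O[Si](C)(C)C(C)(C)C)c3cc(OC)c(OC)cc23)cc1OCc1ccccc1
A4 | alternative 2 | 4-[2-(3-benzyloxy-4-methoxybenzoyl)-4,5-dimethoxyphenyl]-4-[(tert-butyldimethylsilyl)oxy]-3-methylbutan-2-one | COc1ccc(C(=O)c2cc(OC)c(OC)cc2[C@@H](O[Si](C)(C)C(C)(C)C)[C@H](C)C(C)=O)cc1OCc1ccccc1
A5 | alternative 3 | (2S,3S)-4,4,6,7-tetramethoxy-2,3-dimethyl-3,4-dihydronaphthalen-1(2H)-one (trans) | COC1(OC)c2cc(OC)c(OC)cc2C(=O)[C@@H](C)[C@@H]1C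
A6 | alternative 3 | 4,4,6,7-tetramethoxynaphthalen-1(4H)-one | COc1cc2C(=O)C=CC(OC)(OC)c2cc1OC
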